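Assumption: the SMILES is read as robinetinidol-(4α→8)-epigallocatechin, i.e. upper unit 2R,3S,4S (5-deoxy, 2,3-trans-3,4-trans), lower unit 2R,3R (2,3-cis), bond from C4 of the upper unit to C8 of the lower unit.

## Retrosynthetic overview

1. Target ⇐ its nona-O-benzyl ether (all phenols benzylated, both 3-OH free) by hydrogenolysis.
2. Nona-benzyl ether ⇐ one operation that makes three aryl–C bonds: C4–C4a (closes ring C), C4'–C4a' (closes ring F) and C4–C8' (interflavan). The seco partners are an α-hydroxy-β-aryloxy aldehyde (rings A and B) and an aryl epoxy ether (ring D and the second ring B).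
3. Both seco partners ⇐ one erythro epoxy alcohol: Mitsunobu etherification with the ring D phenol (inversion, 2,3-cis pattern), or Payne rearrangement then benzylic opening by the ring A phenoxide (2,3-trans pattern).
4. Epoxy alcohol ⇐ Sharpless kinetic resolution of the vinyl carbinol made from 3,4,5-tris(benzyloxy)benzaldehyde and vinylmagnesium bromide.
5. Ring order: the four benzene rings are bought; ring F closes first and ring C directly after it in the same flask, and C4 is set as the two halves join.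

## Route

Step 1
Reactants: 1 3,4,5-tris(benzyloxy)benzaldehyde; 2 vinylmagnesium bromide
Product: 3 rac-1-[3,4,5-tris(benzyloxy)phenyl]prop-2-en-1-ol
Conditions: THF, −78 → 0 °C; then H2O
Reagents that add atoms: none
Why: Grignard 1,2-addition of the vinyl group to the aryl aldehyde gives the allylic alcohol, left racemic on purpose for the resolution in step 2.

Step 2
Reactants: 3 rac-1-[3,4,5-tris(benzyloxy)phenyl]prop-2-en-1-ol
Product: 4 (S)-[(R)-oxiran-2-yl][3,4,5-tris(benzyloxy)phenyl]methanol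
Conditions: Ti(OiPr)4 (10 mol %), L-(+)-DIPT (15 mol %), tBuOOH (0.45 equiv), 4 Å MS, CH2Cl2, −20 °C
Reagents that add atoms: tert-butyl hydroperoxide, CC(C)(C)OO
Why: Sharpless kinetic resolution (Katsuki–Sharpless epoxidation of a secondary allylic alcohol): with L-(+)-DIPT the (R)-enantiomer of 3 is epoxidised much faster and gives the erythro epoxy alcohol, so the carbinol centre (S after the priority change) is selected and the epoxide centre (R) is set by reagent control, while the slow (S)-enantiomer of 3 is recovered.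

Step 3
Reactants: 4 (S)-[(R)-oxiran-2-yl][3,4,5-tris(benzyloxy)phenyl]methanol; 5 3,5-bis(benzyloxy)phenol
Product: 6 (2R)-2-[(R)-[3,5-bis(benzyloxy)phenoxy][3,4,5-tris(benzyloxy)phenyl]methyl]oxirane
Conditions: PPh3, DIAD, toluene, 0 → 23 °C
Reagents that add atoms: none
Why: Mitsunobu etherification displaces the activated benzylic hydroxyl by the phenol with inversion (S to R), giving the syn aryl ether that maps onto the 2,3-cis lower unit; the epoxide centre is untouched.

Step 4
Reactants: 4 (S)-[(R)-oxiran-2-yl][3,4,5-tris(benzyloxy)phenyl]methanol; 7 3-(benzyloxy)phenol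
Product: 9 (2S,3R)-3-[3-(benzyloxy)phenoxy]-3-[3,4,5-tris(benzyloxy)phenyl]propane-1,2-diol, via trans-epoxy alcohol 8 (not isolated)
Conditions: NaOH (1 equiv), tBuOH/H2O, 23 °C, 1 h; then 7 (2 equiv), 70 °C
Reagents that add atoms: none
Why: Payne rearrangement then epoxide opening: the alkoxide of 4 closes onto its own epoxide carbon with inversion to give the more substituted trans-2,3-epoxy alcohol 8, and the phenoxide opens 8 at the benzylic carbon with inversion (SN2, as known for 3-aryl glycidols), so both centres of the anti diol come from 4 and map onto the 2,3-trans upper unit.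

Step 5
Reactants: 9 (2S,3R)-3-[3-(benzyloxy)phenoxy]-3-[3,4,5-tris(benzyloxy)phenyl]propane-1,2-diol
Product: 10 (2R,3R)-3-[3-(benzyloxy)phenoxy]-2-hydroxy-3-[3,4,5-tris(benzyloxy)phenyl]propanal
Conditions: TEMPO (10 mol %), PhI(OAc)2 (1.1 equiv), CH2Cl2, 0 → 23 °C; used crude at once
Reagents that add atoms: none
Why: Oxoammonium (TEMPO) catalysed oxidation with PhI(OAc)2 as terminal oxidant is selective for the primary hydroxyl over the hindered secondary one and touches neither stereocentre (the descriptor at C2 changes only through priorities).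

Step 6
Reactants: 10 (2R,3R)-3-[3-(benzyloxy)phenoxy]-2-hydroxy-3-[3,4,5-tris(benzyloxy)phenyl]propanal; 6 (2R)-2-[(R)-[3,5-bis(benzyloxy)phenoxy][3,4,5-tris(benzyloxy)phenyl]methyl]oxirane (1.5 equiv)
Product: 13 nona-O-benzyl robinetinidol-(4α→8)-epigallocatechin, via pentabenzyl epigallocatechin 11 (not isolated), via tetrabenzyl leucorobinetinidin 12 (not isolated)
Conditions: AuCl3 (10 mol %), AgOTf (30 mol %), 4 Å MS, CH2Cl2, −20 → 23 °C, 10 added slowly
Reagents that add atoms: none
Why: Proposed new method: one oxophilic Lewis acid (Au(OTf)3 formed from AuCl3/AgOTf) runs three Friedel–Crafts alkylations in one flask — (i) the phloroglucinol ring of 6 attacks the activated terminal epoxide carbon ortho to its ether oxygen (6-endo; closest known reaction: gold-catalysed cycloalkylation of aryl epoxy ethers to chroman-3-ols), closing ring F with both centres untouched (2R,3R, cis) to give 11; (ii) the resorcinol ring of 10 attacks the activated aldehyde para to its benzyloxy group (closest known reaction: acid cyclisation of 3-aryloxypropanals to chroman-4-ols), closing ring C to give 12; (iii) loss of the C4 hydroxyl of 12 gives the oxygen-stabilised flavan-4-yl cation, which C8 of 11 attacks anti to the C3 hydroxyl (closest known reaction: Lewis-acid coupling of flavan-4-yl cations with flavan-3-ols used for procyanidins), setting C4 as S (3,4-trans) by substrate control; slow addition of 10 keeps 11 in excess so the fast intramolecular closures precede the bimolecular step and oligomers are suppressed, and water is the only by-product.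

Step 7
Reactants: 13 nona-O-benzyl robinetinidol-(4α→8)-epigallocatechin
Product: 14 robinetinidol-(4α→8)-epigallocatechin (target)
Conditions: H2 (1 atm), Pd(OH)2/C, THF/MeOH/H2O, 23 °C
Reagents that add atoms: none
Why: Hydrogenolysis of the nine benzyl ethers under neutral conditions touches no stereocentre and leaves the C2–O1 bonds and the acid-stable interflavan bond of the 5-deoxy upper unit intact.

## Compound list

1 | 3,4,5-tris(benzyloxy)benzaldehyde | O=Cc1cc(OCc2ccccc2)c(OCc2ccccc2)c(OCc2ccccc2)c1 | starting material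
2 | vinylmagnesium bromide | C=C[Mg]Br | starting material
3 | rac-1-[3,4,5-tris(benzyloxy)phenyl]prop-2-en-1-ol | OC(C=C)c1cc(OCc2ccccc2)c(OCc2ccccc2)c(OCc2ccccc2)c1 | intermediate
4 | (S)-[(R)-oxiran-2-yl][3,4,5-tris(benzyloxy)phenyl]methanol | O[C@@H](c1cc(OCc2ccccc2)c(OCc2ccccc2)c(OCc2ccccc2)c1)[C@H]1CO1 | intermediate
5 | 3,5-bis(benzyloxy)phenol | Oc1cc(OCc2ccccc2)cc(OCc2ccccc2)c1 | starting material
6 | (2R)-2-[(R)-[3,5-bis(benzyloxy)phenoxy][3,4,5-tris(benzyloxy)phenyl]methyl]oxirane | c1ccc(COc2cc(OCc3ccccc3)cc(O[C@H](c3cc(OCc4ccccc4)c(OCc4ccccc4)c(OCc4ccccc4)c3)[C@H]3CO3)c2)cc1 | intermediate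
7 | 3-(benzyloxy)phenol | Oc1cccc(OCc2ccccc2)c1 | starting material
8 | [(2S,3S)-3-[3,4,5-tris(benzyloxy)phenyl]oxiran-2-yl]methanol | OC[C@@H]1O[C@H]1c1cc(OCc2ccccc2)c(OCc2ccccc2)c(OCc2ccccc2)c1 | intermediate (not isolated)
9 | (2S,3R)-3-[3-(benzyloxy)phenoxy]-3-[3,4,5-tris(benzyloxy)phenyl]propane-1,2-diol | OC[C@H](O)[C@H](Oc1cccc(OCc2ccccc2)c1)c1cc(OCc2ccccc2)c(OCc2ccccc2)c(OCc2ccccc2)c1 | intermediate
10 | (2R,3R)-3-[3-(benzyloxy)phenoxy]-2-hydroxy-3-[3,4,5-tris(benzyloxy)phenyl]propanal | O=C[C@H](O)[C@H](Oc1cccc(OCc2ccccc2)c1)c1cc(OCc2ccccc2)c(OCc2ccccc2)c(OCc2ccccc2)c1 | intermediate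
11 | (2R,3R)-5,7-bis(benzyloxy)-2-[3,4,5-tris(benzyloxy)phenyl]chroman-3-ol (penta-O-benzyl epigallocatechin) | C(c1ccccc1)Oc1cc(OCc2ccccc2)c2c(c1)O[C@H](c1cc(OCc3ccccc3)c(OCc3ccccc3)c(OCc3ccccc3)c1)[C@H](O)C2 | intermediate (not isolated)
12 | (2R,3S)-7-(benzyloxy)-2-[3,4,5-tris(benzyloxy)phenyl]chroman-3,4-diol, both C4 epimers | C(c1ccccc1)Oc1ccc2c(c1)O[C@H](c1cc(OCc3ccccc3)c(OCc3ccccc3)c(OCc3ccccc3)c1)[C@@H](O)C2O | intermediate (not isolated)
13 | (2R,3S,4S)-7-(benzyloxy)-4-[(2R,3R)-5,7-bis(benzyloxy)-3-hydroxy-2-[3,4,5-tris(benzyloxy)phenyl]chroman-8-yl]-2-[3,4,5-tris(benzyloxy)phenyl]chroman-3-ol | C(c1ccccc1)Oc1ccc2c(c1)O[C@H](c1cc(OCc3ccccc3)c(OCc3ccccc3)c(OCc3ccccc3)c1)[C@@H](O)[C@@H]2c1c(OCc3ccccc3)cc(OCc3ccccc3)c2c1O[C@H](c1cc(OCc3ccccc3)c(OCc3ccccc3)c(OCc3ccccc3)c1)[C@H](O)C2 | intermediate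
14 | robinetinidol-(4α→8)-epigallocatechin | Oc1ccc2c(c1)O[C@H](c1cc(O)c(O)c(O)c1)[C@@H](O)[C@@H]2c1c(O)cc(O)c2c1O[C@H](c1cc(O)c(O)c(O)c1)[C@H](O)C2 | target

## Step count and risks

Total step count: 7. Longest linear sequence: 6 (steps 1, 2, 4, 5, 6, 7); step 3 is the side branch from 4.

Steps most likely to fail:

**Step 6 (one-flask triple Friedel–Crafts reaction).** The cation may give some 3,4-cis or C6-linked isomer, or 10 may decompose before it cyclises. The fallback sets out from 10 and 6 and comes back at 13; it separates the ring closures from the coupling. 6 alone with AuCl3/AgOTf gives 11, which is now isolated. 10 with camphorsulfonic acid and 2-ethoxyethanol in CH2Cl2 at 0 °C cyclises and is trapped as (2R,3S)-7-(benzyloxy)-4-(2-ethoxyethoxy)-2-[3,4,5-tris(benzyloxy)phenyl]chroman-3-ol F1 (both C4 epimers), a storable C4 electrophile. F1 and 11 (3 equiv) with TMSOTf in CH2Cl2 at −78 °C then give 13, under the low-temperature regime where 3,4-trans and C8 selectivity of such couplings is best established.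

**Step 5 (selective oxidation to the α-hydroxy aldehyde).** PhI(OAc)2 can cleave 1,2-diols, and the product can over-oxidise, epimerise or dimerise. The fallback sets out from 9 and comes back at 13. 9 with Et3SiCl and imidazole gives (2S,3R)-3-[3-(benzyloxy)phenoxy]-1,2-bis(triethylsilyloxy)-3-[3,4,5-tris(benzyloxy)phenyl]propane F2. Swern conditions ((COCl)2, DMSO, then Et3N, −78 → −30 °C) oxidise the primary silyl ether directly and leave the secondary one, giving (2R,3R)-3-[3-(benzyloxy)phenoxy]-2-(triethylsilyloxy)-3-[3,4,5-tris(benzyloxy)phenyl]propanal F3, which has no free α-hydroxyl. F3 takes the place of 10 in step 6 and gives, through (2R,3S)-7-(benzyloxy)-3-(triethylsilyloxy)-2-[3,4,5-tris(benzyloxy)phenyl]chroman-4-ol F4 (not isolated), the 3-O-triethylsilyl ether of 13 F5. Bu4NF in THF then gives 13.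

**Step 4 (Payne rearrangement and phenoxide opening).** Phenoxide may attack the terminal carbon of 4 instead of the benzylic carbon of 8, or hydroxide may open either epoxide. The fallback sets out from 3 and comes back at 9. The (S)-enriched 3 recovered from step 2 (or racemic 3) is isomerised with Ph3SiOReO3 (2 mol %, Et2O, 0 °C, 1,3-transposition to the conjugated isomer) to (E)-3-[3,4,5-tris(benzyloxy)phenyl]prop-2-en-1-ol F6. Katsuki–Sharpless epoxidation (Ti(OiPr)4, L-(+)-DIPT, tBuOOH, −20 °C) gives 8, now isolated. 7 with Cs2CO3 in DMF at 70 °C (no hydroxide, so no equilibration with 4) opens 8 at the benzylic carbon and gives 9.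

Further compounds

F1 | step 6 | (2R,3S)-7-(benzyloxy)-4-(2-ethoxyethoxy)-2-[3,4,5-tris(benzyloxy)phenyl]chroman-3-ol, both C4 epimers | C(c1ccccc1)Oc1ccc2c(c1)O[C@H](c1cc(OCc3ccccc3)c(OCc3ccccc3)c(OCc3ccccc3)c1)[C@@H](O)C2OCCOCC
F2 | step 5 | (2S,3R)-3-[3-(benzyloxy)phenoxy]-1,2-bis(triethylsilyloxy)-3-[3,4,5-tris(benzyloxy)phenyl]propane | CC[Si](CC)(CC)OC[C@H](O[Si](CC)(CC)CC)[C@H](Oc1cccc(OCc2ccccc2)c1)c1cc(OCc2ccccc2)c(OCc2ccccc2)c(OCc2ccccc2)c1
F3 | step 5 | (2R,3R)-3-[3-(benzyloxy)phenoxy]-2-(triethylsilyloxy)-3-[3,4,5-tris(benzyloxy)phenyl]propanal | O=C[C@H](O[Si](CC)(CC)CC)[C@H](Oc1cccc(OCc2ccccc2)c1)c1cc(OCc2ccccc2)c(OCc2ccccc2)c(OCc2ccccc2)c1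
F4 | step 5 | (2R,3S)-7-(benzyloxy)-3-(triethylsilyloxy)-2-[3,4,5-tris(benzyloxy)phenyl]chroman-4-ol, both C4 epimers | C(c1ccccc1)Oc1ccc2c(c1)O[C@H](c1cc(OCc3ccccc3)c(OCc3ccccc3)c(OCc3ccccc3)c1)[C@@H](O[Si](CC)(CC)CC)C2O
F5 | step 5 | 3-O-triethylsilyl ether of 13 (silyl group on the upper-unit C3 oxygen) | C(c1ccccc1)Oc1ccc2c(c1)O[C@H](c1cc(OCc3ccccc3)c(OCc3ccccc3)c(OCc3ccccc3)c1)[C@@H](O[Si](CC)(CC)CC)[C@@H]2c1c(OCc3ccccc3)cc(OCc3ccccc3)c2c1O[C@H](c1cc(OCc3ccccc3)c(OCc3ccccc3)c(OCc3ccccc3)c1)[C@H](O)C2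
F6 | step 4 | (E)-3-[3,4,5-tris(benzyloxy)phenyl]prop-2-en-1-ol | OC/C=C/c1cc(OCc2ccccc2)c(OCc2ccccc2)c(OCc2ccccc2)c1
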